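All runs were generated by integration with constants of no real substance; noise was put on by code.

Monday's hot flask keeps more of its starting complex than Tuesday's, 81.6 % against 56.1 %, although Tuesday's level runs only from 57.2 % to 54.1 % while its side product grows. So I look for what stays still.

| setting | Tuesday's | Monday's | winter | summer | midnight |
|---|---|---|---|---|---|
| starting complex | 1 mM (fed, over 8.0 s) | 4 mM (fed, over 8.0 s) | 2.0 mM (fed, over 8.0 s) | 2.0 mM (fed, over 8.0 s) | 2.0 mM (fed, over 8.0 s) |
| incoming ligand | 1.4 mM | 1.4 mM | 1.40 mM | 1.40 mM | 1.40 mM |
| temperature | 82 °C | 110 °C | 70 °C | 95 °C | 120 °C |
| remark | run made earlier | run made earlier |  |  |  |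
| time |  |  | 10 min | 10 min | 10 min |

Tuesday's run (percent of the starting complex charged)

| time / min | side product / % | starting complex / % | complex with two exchanged / % | complex with one exchanged / % |
|---|---|---|---|---|
| 0.250 | 0 | 57.2 | 11.2 | 31.1 |
| 0.500 | 0.1 | 55.2 | 16.9 | 24.4 |
| 0.833 | 1.9 | 55.3 | 18.7 | 20.2 |
| 1.50 | 2.1 | 56.1 | 17.4 | 18.6 |
| 3.00 | 5.6 | 54.1 | 13.5 | 16.1 |

Monday's run (percent of the starting complex charged)

| time / s | side product / % | starting complex / % | complex with two exchanged / % | complex with one exchanged / % |
|---|---|---|---|---|
| 10.0 | 0.5 | 83.5 | 1.5 | 15.3 |
| 12.0 | 0.6 | 81.9 | 2.1 | 14.1 |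
| 25.0 | 2.0 | 82.7 | 1.0 | 13.9 |
| 50.0 | 4.1 | 81.6 | 2.1 | 12.7 |

(standard deviation of a reading: 0.5 percentage points)

* which of these there is most of at the end, counted by the starting complex in it, winter (starting complex / complex with one exchanged / complex with two exchanged / side product)
* which of these there is most of at the end, counted by the starting complex in it, summer (starting complex / complex with one exchanged / complex with two exchanged / side product)
* which of these there is most of at the end, counted by the starting complex in it, midnight (starting complex / complex with one exchanged / complex with two exchanged / side product)
* amount of the one of these that there is most of at the end, in percent of the starting complex charged, winter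
* amount of the one of these that there is most of at the end, in percent of the starting complex charged, summer
* amount of the one of these that there is most of at the end, in percent of the starting complex charged, midnight

- steps under discussion: complex with two exchanged + incoming ligand <-> leaving ligand + complex with three exchanged; complex with one exchanged + incoming ligand <-> leaving ligand + complex with two exchanged; leaving ligand + complex with one exchanged -> side product; starting complex + incoming ligand <-> leaving ligand + complex with one exchanged

My candidate is the step-one quotient, [complex with one exchanged][leaving ligand]/([starting complex][incoming ligand]), which is the equilibrium constant of the first exchange if it holds still. Free leaving ligand counts each exchange in the complexes, with complex with three exchanged taken as the gap in the readings. Incoming ligand is the charge minus that and minus the side product. In Tuesday's flask at 1.50 min this gives leaving ligand 0.708 mM and incoming ligand 0.671 mM, so the quotient reads 0.350. At 3.00 min, with leaving ligand 0.752 mM, it reads 0.378, so I freeze it. Monday's last readings leave no gap beyond the scatter, so with leaving ligand 0.676 mM and incoming ligand 0.560 mM the quotient reads 0.188. Carried on geometrically with temperature, that gives 0.150 for midnight.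

Now the bracket for midnight. From below, incoming ligand is the limiting reagent, and each starting complex that leaves takes one, so starting complex does not fall below 30.0 %. From above, I take no drain to side product and leave out deeper exchange. The quotient's quadratic then gives 0.465 mM exchanged, a level of 76.8 %. Deeper exchange frees more leaving ligand, so this figure is an estimate of the ceiling and not a strict bound. The side product pulls the level down from there, and my hand stops at this bracket.

The forecast names starting complex in each flask, at 68 %, 55 % and 46 %. Its midnight value lies inside the bracket: “This is nearly a tie, with starting complex slightly ahead.”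

The flasks give starting complex as the largest, at 65.0 %, 58.0 % and 48.5 %, and midnight's value also lies inside.

    complex with two exchanged + incoming ligand ⇌ leaving ligand + complex with three exchanged (K = 2.40, k = 3.60 M⁻¹ s⁻¹, Ea = 54.0 kJ mol⁻¹, ΔH = −31.0 kJ mol⁻¹)
    complex with one exchanged + incoming ligand ⇌ leaving ligand + complex with two exchanged (K = 2.60, k = 25.0 M⁻¹ s⁻¹, Ea = 41.0 kJ mol⁻¹, ΔH = −82.0 kJ mol⁻¹)
    leaving ligand + complex with one exchanged → side product (k = 1.50 M⁻¹ s⁻¹, Ea = 48.0 kJ mol⁻¹)
    starting complex + incoming ligand ⇌ leaving ligand + complex with one exchanged (K = 0.480, k = 54.0 M⁻¹ s⁻¹, Ea = 59.0 kJ mol⁻¹, ΔH = −24.0 kJ mol⁻¹)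
    (constants at 70 °C)

At midnight's end the quotient stands at 0.164, near the carried 0.150. Midnight's flask ends at 48.5 %, below winter's 65.0 %, and the difference in temperature is the main reason for that gap. Summer read at 40.0 min is the second flask. Its quotient is 0.270 against 0.262 carried to its temperature, and there side product leads with 50.6 % over starting complex at 40.6 %.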